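The ratio of 1.50 equiv of partner to starting material looks generous, so I set out what the flasks are asked to show.

    starting material + partner → target, rate k1*[starting material]^0.5*[partner]^0.5 (k1 = 0.0071 /s)
    target → over-reaction product (k2 = 1.5 × 10⁻⁵ /s)
    partner → decomposed reagent (k3 = 0.016 /s)
    crystals ⇌ target, rate k4*(cs4 - [target]) while solid is left; crystals form when [target] > cs4 (cs4 = 0.10 M, k4 = 0.96 /s)

| setting | elm | larch | birch |
|---|---|---|---|
| starting material | 0.25 M | 0.40 M | 0.60 M |
| partner | 1.50 equiv | 1.50 equiv | 1.50 equiv |
| time | 10 min | 10 min | 10 min |

- what is said of target includes crystals
- crystals is a solid; its amount is given per volume of the solution
- the concentration of target that is asked is that of its free form alone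
- "hardly changes" means that all values lie within two and a half points (for a concentration: within two and a half percent of the largest)
- run time (elm): 10 min

- [target] (only what is free in solution) at the end for elm, larch, birch, in this order
- the shape of the row from first to last (falls all the way / rises all the way / hardly changes / rises, then falls / falls, then rises)

The partner is in excess, yet at the start of elm its decay takes 2.8 times what the coupling takes, so I expect starting material to remain beside a spent excess. I write a for starting material and b for partner, both as fractions of the starting material charged. Taking roots makes the equations straight: the root of a falls at 0.00355 /s times the root of b, and the root of b falls at 0.00800 /s times itself plus 0.00355 /s times the root of a. Neither line holds the charge, and the flasks share 1.50 equiv, so one reckoning serves elm, larch and birch.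

Holding the root of a at a mean m, with c equal to 0.444 times m and y the starting root 1.22, the root of a drops by 0.444 times (y − c·ln(one + y/c)). With m at one it ends at 0.717. Going round with the mean 0.859, so c = 0.381, it ends at 0.700, and the root of b reaches zero at 3.00 min, earlier than 10 min. The partner is thus the limiting reagent.

This gives a reach of 0.510, the fraction of the charge turned into target once partner is gone. The saturated fraction is 0.400 in elm, 0.250 in larch and 0.167 in birch, and the reach is larger than each. While crystals stand, free target returns to its solubility with a time of 1.04 s, and the half-life of dissolved target by the over-reaction step alone in elm, 13 h, is long against the run. So dissolved target stands at 0.100 M, 0.100 M and 0.100 M, and the shape of the row is hardly changes.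

The forecast gave 0.1 M, 0.1 M and 0.1 M, hardly changes, saying “with fast dissolution and very slow over-reaction they hold the free target”.

The flask gives 0.100 M, 0.100 M and 0.100 M, hardly changes. In elm, coupling and decay ran while partner was there, half their turnover done by 0.661 min and 0.454 min, and at 5.00 min partner stood at 0% and starting material at 48.2%. Falling out, half done by 1.79 min, left crystals at 11.5% of the elm charge at 10.0 min, against the reach less the dissolved fraction, 11.0%, and in birch at 10.0 min crystals stood at 35.0% of the charge against 34.4%.

The numbers of this flask come from no measurement; no experiment stands behind them.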